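## The problem

Target 34 is a cis-fused octalin. In the numbering used throughout, C1 carries the (2E,4E)-pentadienoic acid chain, C2 the (E)-but-2-en-2-yl group, C3(Me)=C4 is the ring alkene, C4a and C8a are the fusion carbons, C7 carries the sulfate and C8 a methyl group (ring A = C1–C4, C4a, C8a; ring B = C4a, C5–C8, C8a). Six contiguous stereocentres must be set (1S,2R,4aS,7S,8R,8aR), with both fusion hydrogens, the C1 chain, the C2 butenyl group, the C8 methyl group and the C7 oxygen on one face. The four centres of ring B can be chained: a cis relationship at C4a/C8a can come from a cycloaddition, C8a can send a C8 methylation to the opposite face, and the C8 methyl group can steer hydride delivery to C7. C1 and C2 lie on the chain that becomes ring A and are poorly controlled from ring B, so they need their own source of absolute configuration. The ring alkene is the hard constitutional element: it is trisubstituted, unconjugated and lies between the doubly allylic C2–H and the fusion carbon C4a, so elimination or equilibration cannot be trusted to place it, and acid or base can move it. The sulfate monoester is ionic and acid-labile, and the dienoic acid makes C1–H vinylogously acidic, so both belong at the end and the late steps must be near neutral. The feature that opens a clean ring closure is that C4 is the inner carbon of a vinyl group on C4a, and C3 with its methyl group is the inner carbon of an isopropenyl group on C2. The cis arrangement on ring B holds the two alkenes within reach, and joining them by metathesis fixes the alkene position by construction.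

## Retrosynthesis

**End game.** The O–S bond of the sulfate and the acyl–oxygen bond of a terminal ethyl ester are cut first, taking 34 back to the pyridinium sulfate 33, the hydroxy ester 32 and the silyl ether 31. Putting the charge and the free acid last keeps every earlier intermediate neutral and chromatographable. The forward steps must sulfate a hindered secondary alcohol and then hydrolyse an ester without touching the sulfate.

**Side chain.** The alkene attached to C1 is cut next, giving aldehyde 28 and the four-carbon phosphonate 29. One olefination installs both chain alkenes, which is shorter than building the diene one carbon at a time and avoids having to single out a C1 vinyl group among three other alkenes. Aldehyde 28 comes from ester 26 through alcohol 27. The olefination has to be (E)-selective and must not epimerise C1.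

**Ring A (key cut).** The C3=C4 double bond of 26 is cut to the triene ester 25, which has a vinyl group on C4a and an isopropenyl group on C2. Against an elimination or an aldol-type closure, this cut places the alkene with no positional choice and under neutral conditions. Against a cycloaddition for ring A, it leaves C1 and C2 to be set on an open chain, where a sigmatropic step can control them. The precursor is monocyclic with all six stereocentres already present. The forward reaction has to choose the isopropenyl group over the butenyl group on C2.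

**C1–C2 bond.** Acid 24 (the free acid of 25) is a γ,δ-unsaturated acid twice over, and the C1–C2 bond is cut by an ester-enolate Claisen rearrangement to ester 20, hence to acid 14 and dienol 19. Of the two ways to do this, the one chosen makes the butenyl alkene in the rearrangement. The allylic alcohol is then secondary, and its carbinol centre decides C2 and, through the enolate geometry, C1. The variant with a primary dienol would leave the facial choice to C8a, whose two ring branches are too alike to be trusted. The forward step needs the enolate with C8a trans to the metal-bound oxygen and a chair transition state.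

**Dienol.** The sp2–sp2 bond of 19 is cut to iodoalkene 17 and boronate 18. The C–CH3 and C–I bonds of 17 are cut across the alkyne of 15, which supplies the carbinol centre from the chiral pool. Both forward steps retain alkene geometry.

**Ring B periphery.** Acid 14 is traced through alcohol 12 and the two-fold protected 11 to alcohol 10 and ketone 9. The C8–CH3 bond of 9 is then cut to the enol silane 7. This cut is preferred to enolising a ketone because only the enol silane is regiodefined toward C8. Forward, the methyl group must enter anti to the C8a side chain and the hydride must come from the equatorial side at C7.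

**Ring B.** The vinyl group of 7 comes from aldehyde 6, and the C4a–C8a and C5–C6 bonds of 6 are cut by a Diels–Alder disconnection to diene 4 and acrolein 5. A conjugate addition to a 4-substituted cyclohexenone would give the trans arrangement, whereas the endo cycloaddition gives cis and leaves the enol silane needed next. Diene 4 comes from enone 3, and 3 from aldehyde 1 and ylide 2. The forward cycloaddition carries the whole absolute configuration of ring B.

## Roads not taken

**Alternative 1:** An anionic oxy-Cope rearrangement would disconnect the C4a–C5 bond. Forward, the bridged vinyl carbinol A2, deprotonated with KH and 18-crown-6, would undergo a [3,3] shift that forms C4a–C5, breaks the C3–C7 bridge bond and gives the cis-octalone A1 after protonation.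
- Merits: one concerted step builds ring B, enforces the cis fusion and places C3=C4 by mechanism, with no competition between alkenes. In this respect it is better than the chosen plan, whose ring closure depends on a reactivity difference.
- Weak points: A2 is a bicyclo[2.2.2]octene with a quaternary bridgehead methyl group and four substituted bridge carbons, and its vinyl group must be added syn to the alkene bridge. The enolate formed points to C6 and not to C8, so the C8 methyl group must already be present and becomes epimerisable next to the new ketone. C2–H becomes doubly allylic under strongly basic conditions. No evident source of absolute configuration exists for the bicycle.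
- Comparison: the chosen plan is longer, but each stereocentre has its own named control element and the absolute configuration comes from two understood sources.

**Alternative 2:** An intramolecular allylsilane conjugate addition would disconnect the C8a–C1 bond. Forward, Me3SiOTf would make the allylsilane terminus of enone A4 add to the enone β-carbon, closing ring A and giving the silyl enol ether A3 with a vinyl group on C1.
- Merits: two stereocentres and ring A in one step, and A3 is the same kind of C7=C8 enol silane that the chosen route uses for the C8 methylation, so it matches the chosen plan on that point in fewer steps.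
- Weak points: A4 needs a (Z)-trisubstituted alkene and a C2 centre that is allylic three times over, both exposed to a silyl triflate. C8a and C1 depend on a choice between open transition states. The C1 vinyl group would later have to be singled out among four alkenes to build the dienoic acid.
- Comparison: the chosen plan sets against the shorter sequence a C1 substituent that arrives as a carbonyl group ready for olefination, and C1/C2 set by a closed transition state.

**Alternative 3:** An ester-enolate Claisen ring contraction would also disconnect C1–C2, but from the δ-lactone A6. Forward, A6, after O-silylation of its enolate, would rearrange through a boat so that C1–C2 forms, C4–O breaks and the acid A5 appears with ring A closed and C3=C4 in place.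
- Merits: this is the nearest relative of the chosen plan and is better in step economy. One rearrangement does what esterification, rearrangement and metathesis do here, without ruthenium and without any choice between two alkenes on C2. The ketene acetal geometry is fixed by the ring.
- Weak points: absolute control moves to C4, a carbinol centre that would have to be set by adding a dienyl metal to a ring B aldehyde under uncertain 1,2-induction. The boat bridged across a six-membered lactone is strained, and if it fails there is no second geometry to fall back on.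
- Comparison: the chosen plan sets against this a chair transition state governed by a purchasable carbinol centre and a separate, neutral ring closure.

Key step: step 15

Assumption (step 3): the (S)-configured oxazaborolidinium catalyst is taken to expose the face of acrolein that leads to (1S,2R)-6; if the sense proves opposite, the (R)-catalyst is used and nothing else changes.
Assumption (step 21): the target is drawn as the free hydrogen sulfate and carboxylic acid and is released in that form by a brief cold acidification; for storage it would be kept as a salt.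

## Route

Step 1
Reactants: 1 3-[(4-methoxybenzyl)oxy]propanal; 2 1-(triphenylphosphoranylidene)propan-2-one
Product: 3 (E)-6-[(4-methoxybenzyl)oxy]hex-3-en-2-one
Conditions: CH2Cl2, 23 °C
Reagents that add atoms: none
Why: Wittig olefination with the acetyl-stabilised ylide is (E)-selective and runs without added base, so the β-alkoxy aldehyde cannot eliminate.

Step 2
Reactants: 3 (E)-6-[(4-methoxybenzyl)oxy]hex-3-en-2-one
Product: 4 (E)-{[6-((4-methoxybenzyl)oxy)hexa-1,3-dien-2-yl]oxy}triisopropylsilane
Conditions: i-Pr3SiOTf, Et3N, CH2Cl2, 0 °C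
Reagents that add atoms: triisopropylsilyl trifluoromethanesulfonate, CC(C)[Si](C(C)C)(C(C)C)OS(=O)(=O)C(F)(F)F
Why: Soft enolisation (silyl triflate and amine) removes an α′-methyl proton of the (E)-enone and gives the cross-conjugated 2-silyloxy-1,3-diene; the bulky silyl group is chosen because its enol ethers survive Lewis acids and chromatography.

Step 3
Reactants: 4 (E)-{[6-((4-methoxybenzyl)oxy)hexa-1,3-dien-2-yl]oxy}triisopropylsilane; 5 acrolein
Product: 6 (1S,2R)-2-{2-[(4-methoxybenzyl)oxy]ethyl}-4-[(triisopropylsilyl)oxy]cyclohex-3-ene-1-carbaldehyde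
Conditions: (S)-3,3-diphenyl-1-(o-tolyl)tetrahydro-1H,3H-pyrrolo[1,2-c][1,3,2]oxazaborole·HN(SO2CF3)2 (10 mol %), CH2Cl2, −78 °C; Et3N quench
Reagents that add atoms: none
Why: Catalytic asymmetric Diels–Alder reaction of a 2-silyloxydiene with an enal bound to a chiral cationic oxazaborolidine; the silyloxy group (para) and the terminal alkyl group (ortho) direct the formyl-bearing carbon to the same position, the endo transition state of the (E)-diene puts the formyl group cis to the side chain (C4a/C8a), and the catalyst's choice of enal face sets both centres in the absolute sense.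

Step 4
Reactants: 6 (1S,2R)-2-{2-[(4-methoxybenzyl)oxy]ethyl}-4-[(triisopropylsilyl)oxy]cyclohex-3-ene-1-carbaldehyde
Product: 7 {[(3S,4R)-4-ethenyl-3-{2-[(4-methoxybenzyl)oxy]ethyl}cyclohex-1-en-1-yl]oxy}triisopropylsilane
Conditions: Ph3PCH3Br, KN(SiMe3)2, THF, −78 → 0 °C
Reagents that add atoms: methyltriphenylphosphonium bromide, C[P+](c1ccccc1)(c1ccccc1)c1ccccc1.[Br-]
Why: Wittig methylenation with the non-stabilised ylide at low temperature converts the formyl group into the C4a vinyl group faster than the α-centre can epimerise, and the silyl enol ether is inert to the ylide.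

Step 5
Reactants: 7 {[(3S,4R)-4-ethenyl-3-{2-[(4-methoxybenzyl)oxy]ethyl}cyclohex-1-en-1-yl]oxy}triisopropylsilane
Product: 9 (2R,3S,4R)-4-ethenyl-3-{2-[(4-methoxybenzyl)oxy]ethyl}-2-methylcyclohexan-1-one, via sulfonium enolate 8 (not isolated)
Conditions: [(Me2N)3S][Me3SiF2], MeI, THF, −78 → 0 °C; cold aqueous quench
Reagents that add atoms: iodomethane, C[I]
Why: Fluoride-induced cleavage of the silyl enol ether releases the regiodefined C7/C8 enolate, which is C-methylated in situ (fluoride-mediated alkylation of a silyl enol ether); iodomethane approaches C8 anti to the adjacent C8a side chain, and the pseudo-axial C4a vinyl group blocks the only chair-like approach on the other face, so the methyl group ends up trans to the C8a substituent.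

Step 6
Reactants: 9 (2R,3S,4R)-4-ethenyl-3-{2-[(4-methoxybenzyl)oxy]ethyl}-2-methylcyclohexan-1-one
Product: 10 (1S,2R,3S,4R)-4-ethenyl-3-{2-[(4-methoxybenzyl)oxy]ethyl}-2-methylcyclohexan-1-ol
Conditions: Li[HB(sec-Bu)3], THF, −78 °C; H2O
Reagents that add atoms: none
Why: The bulky trialkylborohydride attacks the C7 carbonyl from the equatorial direction of the chair with an equatorial C8 methyl group and gives the axial alcohol cis to that methyl group, as it does with 2-methylcyclohexanone; the low temperature prevents epimerisation at C8.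

Step 7
Reactants: 10 (1S,2R,3S,4R)-4-ethenyl-3-{2-[(4-methoxybenzyl)oxy]ethyl}-2-methylcyclohexan-1-ol
Product: 11 tert-butyl{[(1S,2R,3S,4R)-4-ethenyl-3-{2-[(4-methoxybenzyl)oxy]ethyl}-2-methylcyclohexyl]oxy}dimethylsilane
Conditions: t-BuMe2SiOTf, 2,6-lutidine, CH2Cl2, −78 → 0 °C
Reagents that add atoms: tert-butyldimethylsilyl trifluoromethanesulfonate, CC(C)(C)[Si](C)(C)OS(=O)(=O)C(F)(F)F
Why: Silyl triflate with a hindered pyridine base silylates even an axial secondary alcohol flanked by a methyl group, and the resulting silyl ether carries the C7 oxygen to the penultimate stage.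

Step 8
Reactants: 11 tert-butyl{[(1S,2R,3S,4R)-4-ethenyl-3-{2-[(4-methoxybenzyl)oxy]ethyl}-2-methylcyclohexyl]oxy}dimethylsilane
Product: 12 2-[(1S,2R,3S,6R)-3-{[tert-butyl(dimethyl)silyl]oxy}-6-ethenyl-2-methylcyclohexyl]ethan-1-ol
Conditions: DDQ, CH2Cl2/aq. NaH2PO4–Na2HPO4 buffer (pH 7), 0 °C
Reagents that add atoms: none
Why: Oxidative cleavage of the 4-methoxybenzyl ether by the quinone goes through the benzylic oxocarbenium ion and leaves the silyl ether and the isolated vinyl group untouched.

Step 9
Reactants: 12 2-[(1S,2R,3S,6R)-3-{[tert-butyl(dimethyl)silyl]oxy}-6-ethenyl-2-methylcyclohexyl]ethan-1-ol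
Product: 14 2-[(1S,2R,3S,6R)-3-{[tert-butyl(dimethyl)silyl]oxy}-6-ethenyl-2-methylcyclohexyl]acetic acid, via aldehyde 13 (not isolated)
Conditions: TEMPO (20 mol %), PhI(OAc)2, MeCN/H2O, 23 °C
Reagents that add atoms: water, O
Why: Nitroxyl-catalysed oxidation with a hypervalent iodine co-oxidant in aqueous acetonitrile takes a primary alcohol through the aldehyde hydrate to the carboxylic acid without touching the alkene or the silyl ether, and the new carbonyl has no α-stereocentre.

Step 10
Reactants: 15 (R)-but-3-yn-2-ol
Product: 17 (2R,3E)-4-iodo-3-methylbut-3-en-2-ol, via alkenylalane 16 (not isolated)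
Conditions: AlMe3, Cp2ZrCl2 (25 mol %), CH2Cl2, 0 → 23 °C; then I2, THF, −30 → 0 °C
Reagents that add atoms: trimethylaluminium, C[Al](C)C; iodine, [I][I]
Why: Zirconium-catalysed syn-carboalumination of the terminal alkyne puts the methyl group on the inner carbon and aluminium on the terminus, iodinolysis with retention gives the (E)-iodoalkene, and the carbinol centre from the chiral pool is not touched.

Step 11
Reactants: 17 (2R,3E)-4-iodo-3-methylbut-3-en-2-ol; 18 4,4,5,5-tetramethyl-2-(prop-1-en-2-yl)-1,3,2-dioxaborolane
Product: 19 (2R,3E)-3,5-dimethylhexa-3,5-dien-2-ol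
Conditions: Pd(PPh3)4 (5 mol %), K3PO4, THF/H2O, 50 °C
Reagents that add atoms: none
Why: Suzuki–Miyaura coupling of an alkenyl iodide with an alkenylboronate retains both alkene geometries and tolerates the free alcohol.

Step 12
Reactants: 14 2-[(1S,2R,3S,6R)-3-{[tert-butyl(dimethyl)silyl]oxy}-6-ethenyl-2-methylcyclohexyl]acetic acid; 19 (2R,3E)-3,5-dimethylhexa-3,5-dien-2-ol
Product: 20 (2R,3E)-3,5-dimethylhexa-3,5-dien-2-yl 2-[(1S,2R,3S,6R)-3-{[tert-butyl(dimethyl)silyl]oxy}-6-ethenyl-2-methylcyclohexyl]acetate
Conditions: DCC, DMAP (10 mol %), CH2Cl2, 0 → 23 °C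
Reagents that add atoms: none
Why: Carbodiimide esterification with an acyl-transfer catalyst (Steglich esterification) joins the unhindered acetic acid arm to the secondary allylic alcohol by acyl substitution, so the allylic C–O bond is never ionised and the (R) configuration is kept.

Step 13
Reactants: 20 (2R,3E)-3,5-dimethylhexa-3,5-dien-2-yl 2-[(1S,2R,3S,6R)-3-{[tert-butyl(dimethyl)silyl]oxy}-6-ethenyl-2-methylcyclohexyl]acetate
Product: 24 (2S,3S,4E)-2-[(1S,2R,3S,6R)-3-{[tert-butyl(dimethyl)silyl]oxy}-6-ethenyl-2-methylcyclohexyl]-4-methyl-3-(prop-1-en-2-yl)hex-4-enoic acid, via lithium enolate 21 (not isolated), via silyl ketene acetal 22 (not isolated), via trimethylsilyl ester 23 (not isolated)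
Conditions: LiN(i-Pr)2, THF, −78 °C; Me3SiCl/Et3N, −78 → 23 °C, then 55 °C; 1 M HCl
Reagents that add atoms: none
Why: Ireland–Claisen rearrangement: kinetic deprotonation in THF without a dipolar cosolvent gives the enolate with C8a trans to O–Li and hence the (E)-silyl ketene acetal; in the chair transition state the carbinol methyl group is equatorial, which makes the new butenyl alkene (E) and fixes the face of the allyl unit so that the (R) carbinol sets C2, while the equatorial isopropenyl group of the (E)-alkene and the axial C8a group give the anti relationship that sets C1.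

Step 14
Reactants: 24 (2S,3S,4E)-2-[(1S,2R,3S,6R)-3-{[tert-butyl(dimethyl)silyl]oxy}-6-ethenyl-2-methylcyclohexyl]-4-methyl-3-(prop-1-en-2-yl)hex-4-enoic acid
Product: 25 methyl (2S,3S,4E)-2-[(1S,2R,3S,6R)-3-{[tert-butyl(dimethyl)silyl]oxy}-6-ethenyl-2-methylcyclohexyl]-4-methyl-3-(prop-1-en-2-yl)hex-4-enoate
Conditions: Me3SiCHN2, PhMe/MeOH, 0 → 23 °C
Reagents that add atoms: (trimethylsilyl)diazomethane, C[Si](C)(C)C=[N+]=[N-]
Why: Diazoalkane methylation of the hindered α-branched acid is fast and neutral and does not epimerise C1.

Step 15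
Reactants: 25 methyl (2S,3S,4E)-2-[(1S,2R,3S,6R)-3-{[tert-butyl(dimethyl)silyl]oxy}-6-ethenyl-2-methylcyclohexyl]-4-methyl-3-(prop-1-en-2-yl)hex-4-enoate
Product: 26 methyl (1S,2R,4aS,7S,8R,8aS)-2-[(2E)-but-2-en-2-yl]-7-{[tert-butyl(dimethyl)silyl]oxy}-3,8-dimethyl-1,2,4a,5,6,7,8,8a-octahydronaphthalene-1-carboxylate
Conditions: (H2IMes)(PCy3)Cl2Ru=CHPh (second-generation Grubbs catalyst, 5–10 mol %), 1,4-benzoquinone (10 mol %), CH2Cl2 (0.005 M), 40 °C
Reagents that add atoms: none
Why: Ring-closing olefin metathesis of a 1,7-diene: the ruthenium benzylidene first exchanges onto the least hindered, monosubstituted C4a vinyl group, the resulting alkylidene at C4 adds in a [2+2] sense to the 1,1-disubstituted isopropenyl alkene on C2, and cycloreversion of the ruthenacyclobutane forms C3=C4 and passes the terminal methylene to the metal, from which it leaves as the volatile two-carbon alkene. The closest known reaction type is the closure of dienes holding one monosubstituted and one 1,1-disubstituted alkene to trisubstituted cyclohexenes with this catalyst class. Ring A closes as a six-membered carbocycle by joining C3 and C4, whose carriers (the C4a vinyl group and the C8a-bound chain) are held cis on ring B, so the cis fusion is already in place and only a low-strain half-chair has to form. No stereocentre is created: C1, C2, C4a and C8a come in from steps 3 and 13, and the neutral conditions leave the doubly allylic C2–H and the ester-activated C1–H untouched and put the double bond where the two alkene carbons were. The selectivity needed is between the isopropenyl and the butenyl group on C2, both of which could give a six-membered ring; it rests on the much lower reactivity of the trisubstituted butenyl alkene, whose engagement would need a more substituted metallacycle and the release of a ruthenium ethylidene. High dilution disfavours intermolecular metathesis at the vinyl group, and the quinone suppresses alkene migration by ruthenium hydrides.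

Step 16
Reactants: 26 methyl (1S,2R,4aS,7S,8R,8aS)-2-[(2E)-but-2-en-2-yl]-7-{[tert-butyl(dimethyl)silyl]oxy}-3,8-dimethyl-1,2,4a,5,6,7,8,8a-octahydronaphthalene-1-carboxylate
Product: 27 [(1S,2R,4aS,7S,8R,8aR)-2-[(2E)-but-2-en-2-yl]-7-{[tert-butyl(dimethyl)silyl]oxy}-3,8-dimethyl-1,2,4a,5,6,7,8,8a-octahydronaphthalen-1-yl]methanol
Conditions: i-Bu2AlH, CH2Cl2, −78 → 0 °C; aq. potassium sodium tartrate
Reagents that add atoms: none
Why: Full reduction of the hindered ester to the primary alcohol with the aluminium hydride is cleaner than a partial reduction, and once the carbonyl is reduced C1 is no longer epimerisable.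

Step 17
Reactants: 27 [(1S,2R,4aS,7S,8R,8aR)-2-[(2E)-but-2-en-2-yl]-7-{[tert-butyl(dimethyl)silyl]oxy}-3,8-dimethyl-1,2,4a,5,6,7,8,8a-octahydronaphthalen-1-yl]methanol
Product: 28 (1S,2R,4aS,7S,8R,8aS)-2-[(2E)-but-2-en-2-yl]-7-{[tert-butyl(dimethyl)silyl]oxy}-3,8-dimethyl-1,2,4a,5,6,7,8,8a-octahydronaphthalene-1-carbaldehyde
Conditions: Dess–Martin periodinane, pyridine, CH2Cl2, 0 → 23 °C
Reagents that add atoms: none
Why: Dess–Martin oxidation with pyridine buffering gives the α-branched aldehyde under conditions that are neither basic nor strongly acidic, so C1 does not epimerise and the ring alkene does not migrate; the aldehyde is used at once.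

Step 18
Reactants: 28 (1S,2R,4aS,7S,8R,8aS)-2-[(2E)-but-2-en-2-yl]-7-{[tert-butyl(dimethyl)silyl]oxy}-3,8-dimethyl-1,2,4a,5,6,7,8,8a-octahydronaphthalene-1-carbaldehyde; 29 triethyl 4-phosphonocrotonate
Product: 31 ethyl (2E,4E)-5-[(1S,2R,4aS,7S,8R,8aR)-2-[(2E)-but-2-en-2-yl]-7-{[tert-butyl(dimethyl)silyl]oxy}-3,8-dimethyl-1,2,4a,5,6,7,8,8a-octahydronaphthalen-1-yl]penta-2,4-dienoate, via lithiated phosphonate 30 (not isolated)
Conditions: LiN(SiMe3)2, THF, −78 → 0 °C
Reagents that add atoms: none
Why: Horner–Wadsworth–Emmons olefination with the lithiated vinylogous phosphonate forms the new alkene (E)-selectively and keeps the (E) geometry of the crotonate unit; the preformed anion, the non-nucleophilic amide base and the low temperature spare the α-stereocentre of the aldehyde.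

Step 19
Reactants: 31 ethyl (2E,4E)-5-[(1S,2R,4aS,7S,8R,8aR)-2-[(2E)-but-2-en-2-yl]-7-{[tert-butyl(dimethyl)silyl]oxy}-3,8-dimethyl-1,2,4a,5,6,7,8,8a-octahydronaphthalen-1-yl]penta-2,4-dienoate
Product: 32 ethyl (2E,4E)-5-[(1S,2R,4aS,7S,8R,8aR)-2-[(2E)-but-2-en-2-yl]-7-hydroxy-3,8-dimethyl-1,2,4a,5,6,7,8,8a-octahydronaphthalen-1-yl]penta-2,4-dienoate
Conditions: HF·pyridine, pyridine, THF, 0 → 23 °C
Reagents that add atoms: none
Why: Buffered hydrogen fluoride–pyridine removes the secondary silyl ether without the basicity of ammonium fluorides, which could deprotonate the vinylogously acidic C1–H.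

Step 20
Reactants: 32 ethyl (2E,4E)-5-[(1S,2R,4aS,7S,8R,8aR)-2-[(2E)-but-2-en-2-yl]-7-hydroxy-3,8-dimethyl-1,2,4a,5,6,7,8,8a-octahydronaphthalen-1-yl]penta-2,4-dienoate
Product: 33 pyridinium salt of ethyl (2E,4E)-5-[(1S,2R,4aS,7S,8R,8aR)-2-[(2E)-but-2-en-2-yl]-3,8-dimethyl-7-(sulfonatooxy)-1,2,4a,5,6,7,8,8a-octahydronaphthalen-1-yl]penta-2,4-dienoate
Conditions: SO3·pyridine, pyridine, 23 → 50 °C
Reagents that add atoms: sulfur trioxide–pyridine complex, O=S(=O)([O-])[n+]1ccccc1
Why: O-Sulfation of a secondary alcohol with the sulfur trioxide–amine complex is a standard route to sulfate monoesters; the medium is weakly basic, so neither the alkenes nor C1 are at risk.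

Step 21
Reactants: 33 pyridinium salt of ethyl (2E,4E)-5-[(1S,2R,4aS,7S,8R,8aR)-2-[(2E)-but-2-en-2-yl]-3,8-dimethyl-7-(sulfonatooxy)-1,2,4a,5,6,7,8,8a-octahydronaphthalen-1-yl]penta-2,4-dienoate
Product: 34 (2E,4E)-5-[(1S,2R,4aS,7S,8R,8aR)-2-[(2E)-but-2-en-2-yl]-3,8-dimethyl-7-(sulfooxy)-1,2,4a,5,6,7,8,8a-octahydronaphthalen-1-yl]penta-2,4-dienoic acid
Conditions: LiOH, THF/H2O, 0 → 23 °C; then 1 M HCl to pH 2, 0 °C, reversed-phase isolation
Reagents that add atoms: lithium hydroxide, [Li+].[OH-]
Why: Saponification of the ethyl ester; sulfate monoester anions resist alkaline hydrolysis, and a brief cold acidification releases the free acid form without time for sulfate solvolysis.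

## Compound list

Remark: the descriptor at C8a changes between R and S along the route (S in 26 and 28, R in 27 and 31–34) only because the CIP rank of C1 against C8 changes with the C1 substituent; the spatial arrangement is the same throughout.

1 | 3-[(4-methoxybenzyl)oxy]propanal | COc1ccc(COCCC=O)cc1 | starting material
2 | 1-(triphenylphosphoranylidene)propan-2-one | CC(=O)C=P(c1ccccc1)(c1ccccc1)c1ccccc1 | starting material
3 | (E)-6-[(4-methoxybenzyl)oxy]hex-3-en-2-one | COc1ccc(COCC/C=C/C(C)=O)cc1 | intermediate
4 | (E)-{[6-((4-methoxybenzyl)oxy)hexa-1,3-dien-2-yl]oxy}triisopropylsilane | COc1ccc(COCC/C=C/C(=C)O[Si](C(C)C)(C(C)C)C(C)C)cc1 | intermediate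
5 | acrolein (prop-2-enal) | C=CC=O | starting material
6 | (1S,2R)-2-{2-[(4-methoxybenzyl)oxy]ethyl}-4-[(triisopropylsilyl)oxy]cyclohex-3-ene-1-carbaldehyde | COc1ccc(COCC[C@@H]2C=C(O[Si](C(C)C)(C(C)C)C(C)C)CC[C@@H]2C=O)cc1 | intermediate
7 | {[(3S,4R)-4-ethenyl-3-{2-[(4-methoxybenzyl)oxy]ethyl}cyclohex-1-en-1-yl]oxy}triisopropylsilane | COc1ccc(COCC[C@@H]2C=C(O[Si](C(C)C)(C(C)C)C(C)C)CC[C@@H]2C=C)cc1 | intermediate
8 | tris(dimethylamino)sulfonium (3S,4R)-4-ethenyl-3-{2-[(4-methoxybenzyl)oxy]ethyl}cyclohex-1-en-1-olate | COc1ccc(COCC[C@@H]2C=C([O-])CC[C@@H]2C=C)cc1.CN(C)[S+](N(C)C)N(C)C | intermediate (not isolated)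
9 | (2R,3S,4R)-4-ethenyl-3-{2-[(4-methoxybenzyl)oxy]ethyl}-2-methylcyclohexan-1-one | COc1ccc(COCC[C@@H]2[C@@H](C)C(=O)CC[C@@H]2C=C)cc1 | intermediate
10 | (1S,2R,3S,4R)-4-ethenyl-3-{2-[(4-methoxybenzyl)oxy]ethyl}-2-methylcyclohexan-1-ol | COc1ccc(COCC[C@@H]2[C@@H](C)[C@@H](O)CC[C@@H]2C=C)cc1 | intermediate
11 | tert-butyl{[(1S,2R,3S,4R)-4-ethenyl-3-{2-[(4-methoxybenzyl)oxy]ethyl}-2-methylcyclohexyl]oxy}dimethylsilane | COc1ccc(COCC[C@@H]2[C@@H](C)[C@@H](O[Si](C)(C)C(C)(C)C)CC[C@@H]2C=C)cc1 | intermediate
12 | 2-[(1S,2R,3S,6R)-3-{[tert-butyl(dimethyl)silyl]oxy}-6-ethenyl-2-methylcyclohexyl]ethan-1-ol | OCC[C@@H]1[C@@H](C)[C@@H](O[Si](C)(C)C(C)(C)C)CC[C@@H]1C=C | intermediate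
13 | 2-[(1S,2R,3S,6R)-3-{[tert-butyl(dimethyl)silyl]oxy}-6-ethenyl-2-methylcyclohexyl]acetaldehyde | O=CC[C@@H]1[C@@H](C)[C@@H](O[Si](C)(C)C(C)(C)C)CC[C@@H]1C=C | intermediate (not isolated)
14 | 2-[(1S,2R,3S,6R)-3-{[tert-butyl(dimethyl)silyl]oxy}-6-ethenyl-2-methylcyclohexyl]acetic acid | OC(=O)C[C@@H]1[C@@H](C)[C@@H](O[Si](C)(C)C(C)(C)C)CC[C@@H]1C=C | intermediate
15 | (R)-but-3-yn-2-ol | C[C@@H](O)C#C | starting material
16 | dimethyl[(1E,3R)-3-[(dimethylalumanyl)oxy]-2-methylbut-1-en-1-yl]alumane | C[C@@H](O[Al](C)C)/C(C)=C/[Al](C)C | intermediate (not isolated)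
17 | (2R,3E)-4-iodo-3-methylbut-3-en-2-ol | C[C@@H](O)/C(C)=C/I | intermediate
18 | 4,4,5,5-tetramethyl-2-(prop-1-en-2-yl)-1,3,2-dioxaborolane | CC(=C)B1OC(C)(C)C(C)(C)O1 | starting material
19 | (2R,3E)-3,5-dimethylhexa-3,5-dien-2-ol | C[C@@H](O)/C(C)=C/C(C)=C | intermediate
20 | (2R,3E)-3,5-dimethylhexa-3,5-dien-2-yl 2-[(1S,2R,3S,6R)-3-{[tert-butyl(dimethyl)silyl]oxy}-6-ethenyl-2-methylcyclohexyl]acetate | C=C(C)/C=C(C)/[C@@H](C)OC(=O)C[C@@H]1[C@@H](C)[C@@H](O[Si](C)(C)C(C)(C)C)CC[C@@H]1C=C | intermediate
21 | lithium enolate of ester 20 (ring carbon trans to O–Li) | [Li+].[O-]/C(O[C@H](C)/C(C)=C/C(C)=C)=C/[C@@H]1[C@@H](C)[C@@H](O[Si](C)(C)C(C)(C)C)CC[C@@H]1C=C | intermediate (not isolated)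
22 | (E)-O-trimethylsilyl ketene acetal of ester 20 (ring carbon trans to O–Si) | C[Si](C)(C)O/C(O[C@H](C)/C(C)=C/C(C)=C)=C/[C@@H]1[C@@H](C)[C@@H](O[Si](C)(C)C(C)(C)C)CC[C@@H]1C=C | intermediate (not isolated)
23 | trimethylsilyl (2S,3S,4E)-2-[(1S,2R,3S,6R)-3-{[tert-butyl(dimethyl)silyl]oxy}-6-ethenyl-2-methylcyclohexyl]-4-methyl-3-(prop-1-en-2-yl)hex-4-enoate | C/C=C(\C)[C@H](C(C)=C)[C@@H](C(=O)O[Si](C)(C)C)[C@@H]1[C@@H](C)[C@@H](O[Si](C)(C)C(C)(C)C)CC[C@@H]1C=C | intermediate (not isolated)
24 | (2S,3S,4E)-2-[(1S,2R,3S,6R)-3-{[tert-butyl(dimethyl)silyl]oxy}-6-ethenyl-2-methylcyclohexyl]-4-methyl-3-(prop-1-en-2-yl)hex-4-enoic acid | C/C=C(\C)[C@H](C(C)=C)[C@@H](C(=O)O)[C@@H]1[C@@H](C)[C@@H](O[Si](C)(C)C(C)(C)C)CC[C@@H]1C=C | intermediate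
25 | methyl (2S,3S,4E)-2-[(1S,2R,3S,6R)-3-{[tert-butyl(dimethyl)silyl]oxy}-6-ethenyl-2-methylcyclohexyl]-4-methyl-3-(prop-1-en-2-yl)hex-4-enoate | C/C=C(\C)[C@H](C(C)=C)[C@@H](C(=O)OC)[C@@H]1[C@@H](C)[C@@H](O[Si](C)(C)C(C)(C)C)CC[C@@H]1C=C | intermediate
26 | methyl (1S,2R,4aS,7S,8R,8aS)-2-[(2E)-but-2-en-2-yl]-7-{[tert-butyl(dimethyl)silyl]oxy}-3,8-dimethyl-1,2,4a,5,6,7,8,8a-octahydronaphthalene-1-carboxylate | C/C=C(\C)[C@@H]1C(C)=C[C@H]2CC[C@H](O[Si](C)(C)C(C)(C)C)[C@H](C)[C@H]2[C@@H]1C(=O)OC | intermediate
27 | [(1S,2R,4aS,7S,8R,8aR)-2-[(2E)-but-2-en-2-yl]-7-{[tert-butyl(dimethyl)silyl]oxy}-3,8-dimethyl-1,2,4a,5,6,7,8,8a-octahydronaphthalen-1-yl]methanol | C/C=C(\C)[C@@H]1C(C)=C[C@H]2CC[C@H](O[Si](C)(C)C(C)(C)C)[C@H](C)[C@H]2[C@@H]1CO | intermediate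
28 | (1S,2R,4aS,7S,8R,8aS)-2-[(2E)-but-2-en-2-yl]-7-{[tert-butyl(dimethyl)silyl]oxy}-3,8-dimethyl-1,2,4a,5,6,7,8,8a-octahydronaphthalene-1-carbaldehyde | C/C=C(\C)[C@@H]1C(C)=C[C@H]2CC[C@H](O[Si](C)(C)C(C)(C)C)[C@H](C)[C@H]2[C@@H]1C=O | intermediate
29 | triethyl 4-phosphonocrotonate | CCOC(=O)/C=C/CP(=O)(OCC)OCC | starting material
30 | lithium salt of triethyl 4-phosphonocrotonate (carbanion at C4) | [Li+].CCOC(=O)/C=C/[CH-]P(=O)(OCC)OCC | intermediate (not isolated)
31 | ethyl (2E,4E)-5-[(1S,2R,4aS,7S,8R,8aR)-2-[(2E)-but-2-en-2-yl]-7-{[tert-butyl(dimethyl)silyl]oxy}-3,8-dimethyl-1,2,4a,5,6,7,8,8a-octahydronaphthalen-1-yl]penta-2,4-dienoate | C/C=C(\C)[C@@H]1C(C)=C[C@H]2CC[C@H](O[Si](C)(C)C(C)(C)C)[C@H](C)[C@H]2[C@@H]1/C=C/C=C/C(=O)OCC | intermediate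
32 | ethyl (2E,4E)-5-[(1S,2R,4aS,7S,8R,8aR)-2-[(2E)-but-2-en-2-yl]-7-hydroxy-3,8-dimethyl-1,2,4a,5,6,7,8,8a-octahydronaphthalen-1-yl]penta-2,4-dienoate | C/C=C(\C)[C@@H]1C(C)=C[C@H]2CC[C@H](O)[C@H](C)[C@H]2[C@@H]1/C=C/C=C/C(=O)OCC | intermediate
33 | pyridinium salt of ethyl (2E,4E)-5-[(1S,2R,4aS,7S,8R,8aR)-2-[(2E)-but-2-en-2-yl]-3,8-dimethyl-7-(sulfonatooxy)-1,2,4a,5,6,7,8,8a-octahydronaphthalen-1-yl]penta-2,4-dienoate | C/C=C(\C)[C@@H]1C(C)=C[C@H]2CC[C@H](OS(=O)(=O)[O-])[C@H](C)[C@H]2[C@@H]1/C=C/C=C/C(=O)OCC.c1cc[nH+]cc1 | intermediate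
34 | (2E,4E)-5-[(1S,2R,4aS,7S,8R,8aR)-2-[(2E)-but-2-en-2-yl]-3,8-dimethyl-7-(sulfooxy)-1,2,4a,5,6,7,8,8a-octahydronaphthalen-1-yl]penta-2,4-dienoic acid | C/C=C(\C)[C@@H]1C(C)=C[C@H]2CC[C@H](OS(=O)(=O)O)[C@H](C)[C@H]2[C@@H]1/C=C/C=C/C(=O)O | target

## Step count and least certain steps

Total step count: 21. Longest linear sequence: 19 steps (steps 1–9 and 12–21, from aldehyde 1); the dienol branch is 2 steps (steps 10 and 11).

**Step 15 (key step).**
- What may go wrong: ring closure through the butenyl alkene with loss of a three-carbon alkene instead of the two-carbon one, or slow closure followed by alkene migration and intermolecular metathesis at the vinyl group.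
- Why: both alkenes on C2 can give a six-membered ring, and closure through the butenyl group would relieve the cis C1/C2 arrangement, which partly offsets the intrinsic preference for the less substituted alkene.
- Fallback (masking instead of relying on rate): starting from 25, the most electron-rich, trisubstituted butenyl alkene is epoxidised chemoselectively (m-CPBA, NaHCO3, CH2Cl2, −20 °C) to the epoxy diene ester F1, on either oxirane face since both are carried on. With only the vinyl and isopropenyl groups left, the same ruthenium carbene closes ring A to the epoxy octalin ester F2. Stereospecific oxygen transfer from the oxirane to a rhodium carbenoid (dimethyl diazomalonate, Rh2(OAc)4 catalyst, warm toluene) restores the (E)-butenyl alkene with retention and rejoins the route at 26.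

**Step 3.**
- What may go wrong: erosion of facial or endo selectivity with the unsubstituted enal, epimerisation of the formyl-bearing centre from cis to trans on the Lewis acid or on silica, or Lewis acid-promoted addition of the product enol ether to acrolein.
- Why: the α-unsubstituted enal is the least tightly organised dienophile for this catalyst class, and the cis aldehyde is the less stable epimer.
- Fallback (a dienophile that cannot epimerise, with the formyl group reached by redox): starting from diene 4, cycloaddition with 2,2,2-trifluoroethyl acrylate under the same type of chiral oxazaborolidinium catalysis gives the trifluoroethyl ester F3. Reduction with i-Bu2AlH gives the primary alcohol F4, and Dess–Martin oxidation gives aldehyde 6, which is taken directly into step 4.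

**Step 5.**
- What may go wrong: proton exchange between the free enolate and the product ketone, leading to loss of regiochemistry, double methylation or epimerisation at C8; sluggish cleavage of the bulky Si–O bond.
- Why: the fluoride-generated enolate is strongly basic and the product is an enolisable ketone.
- Fallback (no enolate at all): starting from 7, Simmons–Smith cyclopropanation (Et2Zn, CH2I2, CH2Cl2, 0 °C) of the electron-rich enol ether delivers the methylene group to the face opposite the C8a side chain, well before the vinyl group reacts, and gives the silyloxycyclopropane F5. Desilylation (n-Bu4NF) and acid-induced opening of the cyclopropanol at the C7–CH2 bond (p-TsOH) then give ketone 9, with the C8 configuration fixed in the cyclopropanation.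

**Step 13.**
- What may go wrong: leakage through a boat transition state or through the minor enolate geometry, which would erode the configuration at C1.
- Why: in the chair the C8a group is axial and faces the methyl group on the central allyl carbon.
- Fallback (both geometric elements inverted so that C8a becomes equatorial): starting from acid 14, the partner is made from purchased (S)-but-3-yn-2-ol F6. Copper-catalysed anti-carbomagnesiation (MeMgBr, CuI) and iodination give (2S,3Z)-4-iodo-3-methylbut-3-en-2-ol F7, and Suzuki–Miyaura coupling with 18 gives (2S,3Z)-3,5-dimethylhexa-3,5-dien-2-ol F8. Steglich esterification of 14 with F8 gives the ester F9. Enolisation with LiN(i-Pr)2 in THF/DMPU gives the enolate with C8a cis to O–Li, and the chair with C8a equatorial and the isopropenyl group axial converges on the same acid 24. The allylic 1,3-strain of the (Z)-alkene enforces the chirality transfer.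

## Further compounds

F1 | step 15 | methyl (2S,3S)-2-[(1S,2R,3S,6R)-3-{[tert-butyl(dimethyl)silyl]oxy}-6-ethenyl-2-methylcyclohexyl]-4-methyl-3-(2,3-dimethyloxiran-2-yl)pent-4-enoate (oxirane methyl groups cis; one of the two oxirane-face diastereomers drawn) | C[C@H]1O[C@]1(C)[C@H](C(C)=C)[C@@H](C(=O)OC)[C@@H]1[C@@H](C)[C@@H](O[Si](C)(C)C(C)(C)C)CC[C@@H]1C=C
F2 | step 15 | methyl (1S,2S,4aS,7S,8R,8aS)-7-{[tert-butyl(dimethyl)silyl]oxy}-2-(2,3-dimethyloxiran-2-yl)-3,8-dimethyl-1,2,4a,5,6,7,8,8a-octahydronaphthalene-1-carboxylate (same oxirane diastereomer as F1) | C[C@H]1O[C@]1(C)[C@@H]1C(C)=C[C@H]2CC[C@H](O[Si](C)(C)C(C)(C)C)[C@H](C)[C@H]2[C@@H]1C(=O)OC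
F3 | step 3 | 2,2,2-trifluoroethyl (1S,2R)-2-{2-[(4-methoxybenzyl)oxy]ethyl}-4-[(triisopropylsilyl)oxy]cyclohex-3-ene-1-carboxylate | COc1ccc(COCC[C@@H]2C=C(O[Si](C(C)C)(C(C)C)C(C)C)CC[C@@H]2C(=O)OCC(F)(F)F)cc1
F4 | step 3 | [(1S,2S)-2-{2-[(4-methoxybenzyl)oxy]ethyl}-4-[(triisopropylsilyl)oxy]cyclohex-3-en-1-yl]methanol | COc1ccc(COCC[C@@H]2C=C(O[Si](C(C)C)(C(C)C)C(C)C)CC[C@@H]2CO)cc1
F5 | step 5 | silyloxycyclopropane from 7: 4-ethenyl-3-{2-[(4-methoxybenzyl)oxy]ethyl}-1-[(triisopropylsilyl)oxy]bicyclo[4.1.0]heptane numbered from the silyloxy carbon, methylene bridge anti to the side chain | COc1ccc(COCC[C@@H]2[C@H]3C[C@@]3(O[Si](C(C)C)(C(C)C)C(C)C)CC[C@@H]2C=C)cc1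
F6 | step 13 | (S)-but-3-yn-2-ol (purchased) | C[C@H](O)C#C
F7 | step 13 | (2S,3Z)-4-iodo-3-methylbut-3-en-2-ol | C[C@H](O)/C(C)=C\I
F8 | step 13 | (2S,3Z)-3,5-dimethylhexa-3,5-dien-2-ol | C[C@H](O)/C(C)=C\C(C)=C
F9 | step 13 | (2S,3Z)-3,5-dimethylhexa-3,5-dien-2-yl 2-[(1S,2R,3S,6R)-3-{[tert-butyl(dimethyl)silyl]oxy}-6-ethenyl-2-methylcyclohexyl]acetate | C=C(C)\C=C(C)/[C@H](C)OC(=O)C[C@@H]1[C@@H](C)[C@@H](O[Si](C)(C)C(C)(C)C)CC[C@@H]1C=C
A1 | alternative 1 | cis-octalone with C7 ketone and C1 silyloxymethyl arm | C/C=C(\C)[C@@H]1C(C)=C[C@H]2CCC(=O)[C@H](C)[C@H]2[C@@H]1CO[Si](C)(C)C(C)(C)C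
A2 | alternative 1 | bridged vinyl carbinol: bicyclo[2.2.2]octene with bridgeheads C3 (methyl) and C8a, alkene bridge C4=C4a, and the C7 carbinol carrying a vinyl group syn to that alkene | C/C=C(\C)[C@@H]1[C@]2(C)C=C[C@@H]([C@@H](C)[C@@]2(O)C=C)[C@@H]1CO[Si](C)(C)C(C)(C)C
A3 | alternative 2 | cis-fused C7=C8 trimethylsilyl enol ether with a vinyl group on C1 | C/C=C(\C)[C@@H]1C(C)=C[C@H]2CCC(O[Si](C)(C)C)=C[C@H]2[C@@H]1C=C
A4 | alternative 2 | 4-substituted cyclohex-2-enone carrying the (Z)-alkenyl chain with butenyl and (E)-allylsilane groups on C2 | C/C=C(\C)[C@@H](/C=C/C[Si](C)(C)C)/C(C)=C\[C@H]1CCC(=O)C=C1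
A5 | alternative 3 | ring A carboxylic acid with C7 silyl ether | C/C=C(\C)[C@@H]1C(C)=C[C@H]2CC[C@H](O[Si](C)(C)C(C)(C)C)[C@H](C)[C@H]2[C@@H]1C(=O)O
A6 | alternative 3 | δ-lactone cis-fused to ring B (carbonyl joined to C1, ring oxygen on C4) with an (E,E)-2,4-dimethylhexa-2,4-dienyl-type chain on C4 | C/C=C(C)/C=C(\C)[C@@H]1OC(=O)C[C@@H]2[C@@H](C)[C@@H](O[Si](C)(C)C(C)(C)C)CC[C@H]12
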